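**North-east run.** With J at 20.0% of the Z and D charged, the north-east run levels off at Q 12.9%. The south run has J at 40.0%, so the bench rule, Q in proportion to J dosed, promises 25.8% there. The late south readings of Q average 19.7%, less than that.

| flask | Z | D | J | remark | time |
|---|---|---|---|---|---|
| south | 19 mM | 19 mM | 15.2 mM (fed, over 12 s) | the very flask that is asked about, followed so far |  |
| north-east | 19 mM | 19 mM | 7.6 mM (fed, over 12 s) | run made earlier |  |
| flask | 19 mM | 19 mM | 15.2 mM (fed, over 12 s) |  | 2.0 h |
- south (time / min: Q / %, D / %): 3.00: 15.8, 48.3; 4.00: 16.5, 48.7; 6.00: 17.8, 48.8; 10.0: 19.6, 48.1; 15.0: 19.5, 48.1; 25.0: 19.8, 48.3; 40.0: 19.9, 48.0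
- north-east (time / min: Q / %, D / %): 6.00: 12.2, 48.9; 10.0: 12.3, 48.0; 15.0: 12.8, 49.0; 25.0: 12.9, 48.1; 40.0: 12.7, 49.5; 60.0: 13.2, 48.9; 80.0: 12.9, 49.2

(each reading ± 0.5 percentage points)
- the state of affairs at 2.0 h: stopped, and by what, or still going (all of Z has reacted / J has run out first / it is still moving)
- Q at 2.0 h, in percent of the Z and D together charged
- D at 2.0 h, in percent of the Z and D together charged
- J is single-handed; Z and D are mirror images of each other, charged as a racemate, each of them at the stated concentration
- what was read earlier has a scatter of 0.5 percentage points, one standard deviation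
- candidate steps: 2 J -> L; J + D -> E; J + Z -> Q
- the reaction counts as stopped when no species that holds the Z and D together changes by six tenths of a point or more over the second half of the time
- the handed part of J does not stay in what it makes, so the products of the two hands are mirror images too

**The border.** Take J, Z and Q as fractions of the charge, and let J also pair off into L. Each J caught by Z then costs w·J/Z more J. With Z held at its mean m, the charge j yields Q = (m/w)·ln(1 + w·j/m). In the north-east run m is 43.5%. Since w = (m/Q)·ln(1 + w·j/m), start at 3 and go round three times. The waste number, J lost to L per J caught at equal fractions of J and Z, reads 2.83 from the north-east readings. Proportion needs w times charged J per charged Z well below one, but that product is 1.13 north-east and 2.26 south.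

**My reckoning.** For the south flask, Z at full charge gives Q 20.9%. Putting that back into m gives 18.9%, then 19.1%. Q stands still in the south run with Z reckoned near 30.3%, above zero, which points to J as the limiting reagent. The south readings of D average 48.3%.

**The forecast.** It says J has run out first, Q 19.8% (19.4% to 20.2%) and D 48.3% (47.9% to 48.7%), since “Nothing further should happen by 2 h”. Its Q lies above mine.

**The result.** South flask: J has run out first, Q 19.3%, D 48.5%.

    2 J → L (k = 0.490 L mol⁻¹ s⁻¹)
    J + D → E (k = 0.0220 L mol⁻¹ s⁻¹)
    J + Z → Q (k = 0.360 L mol⁻¹ s⁻¹)

At 2.00 h the south flask has J at 0% and L at 3.66 mM, which took 48.1% of charged J. For that flask the waste number put 52.2% of charged J outside Q, a share that holds E too.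

**Neighbour flask.** With 6.1 mM of J, j is 16.1%. Z at full charge gives Q 11.4%, and one round gives 11.1%. That flask gives Q 10.8%, with J at 0%.

All runs are calculated with made-up constants; noise was put on by code.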